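The total of product and quenched reagent cannot pass the 0.600 M of partner charged to this flask, since each takes one partner. The protic impurity claims 0.150 M, leaving a margin of 0.450 M for product.

| setting | larch | maple | flask |
|---|---|---|---|
| left-handed substrate | 0.50 M | 0.50 M | 0.50 M |
| right-handed substrate | 0.50 M | 0.50 M | 0.50 M |
| partner | 0.60 M | 0.60 M | 0.600 M |
| protic impurity | 0.15 M | 0.15 M | 0.150 M |
| free catalyst | 1 mM | 1 mM | 1.0 mM |
| added ligand | 2.3 mM | 5.2 mM | 3.5 mM |
| remark | run made earlier | run made earlier |  |
| time |  |  | 5.0 d |

- larch (time / d: left-handed product / %, right-handed product / %, left-handed substrate / %): 1.25: 5.4, 2.7, 47.2; 2.50: 7.6, 3.3, 41.7; 4.00: 7.8, 4.3, 40.1; 5.00: 11.5, 5.1, 38.9; 6.00: 12.1, 7.3, 38.8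
- maple (time / d: left-handed product / %, right-handed product / %, left-handed substrate / %): 1.25: 5.3, 2.2, 46.2; 2.50: 6.9, 3.1, 44.2; 4.00: 7.2, 5.4, 43.1; 5.00: 10.8, 5.7, 40.8; 6.00: 11.2, 7.3, 37.6

(standard deviation of a reading: 1 percentage point)

- free catalyst is single-handed; left-handed substrate and right-handed substrate are mirror images of each other, charged as a racemate, each of them at the stated concentration
- what may be going on: free catalyst -> spent catalyst; free catalyst + left-handed substrate <-> catalyst intermediate A; free catalyst + right-handed substrate <-> catalyst intermediate B; partner + protic impurity -> quenched reagent; free catalyst + added ligand <-> idle complex; partner + catalyst intermediate B -> free catalyst + right-handed product; partner + catalyst intermediate A -> free catalyst + left-handed product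
- an excess is the difference of the two amounts in percent of their sum
- an excess is below zero if the other one leads

- excess of left-handed product over right-handed product in the product at 12 h
- excess of left-handed product over right-handed product in the product at 5.0 d
- part of the left-handed substrate and right-handed substrate charged together that has reacted at 5.0 d

For the bench: the flask's ligand lies between those of larch and maple, so their mean readings serve. Total product in larch and maple averages 10.4% at 2.50 d and 18.9% at 6.00 d. The assumption here is that the impurity has taken its partner by 2.50 d. Then [partner] in these runs is about 0.345 M there and 0.260 M at 6.00 d.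

Call κ the partner turned into product per day, over mean [partner], a pseudo-first-order constant read from these scattered means: 0.0802 /d. A first round at constant [partner] gives 17.4% at 5.0 d. Putting that back lowers mean [partner], and the second round gives 16.7%. Keep the flask closed: any further protic impurity comes off the margin.

The forecast gave excesses of 38% at 12 h and 32% at 5.0 d, and 16% reacted, this last slightly below the reckoning here, citing the “faster left-handed substrate depleting preferentially”. The flask gives excesses of 33.4% and 31.5%, and 16.6% reacted.

    free catalyst → spent catalyst (k = 0.00290 /h)
    free catalyst + left-handed substrate ⇌ catalyst intermediate A (K = 2.00 /M, k = 420 /M/h)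
    free catalyst + right-handed substrate ⇌ catalyst intermediate B (K = 4.30 /M, k = 4200 /M/h)
    partner + protic impurity → quenched reagent (k = 0.190 /M/h)
    free catalyst + added ligand ⇌ idle complex (K = 270 /M, k = 5.20 /M/h)
    partner + catalyst intermediate B → free catalyst + right-handed product (k = 2.90 /M/h)
    partner + catalyst intermediate A → free catalyst + left-handed product (k = 13.0 /M/h)

In this flask, partner's half-life by quenching, concentrations held at charge, is 1.0 d, shorter than the 5.0 d of the run, and by 5.00 d it has grown to 4400 d, with protic impurity at 0.023% of its charge. By 2.50 d that step has 99.2% of its turnover up to 5.0 d behind it, and partner then goes from 58.3% to 47.5% of its charge. On that last amount, κ gives 0.0229 M/d of product at 5.00 d.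

In the neighbour flask with 2.4 M of partner, the same two rounds from the start give 90.2%, then 72.1%. The computed part reacted in that flask is 64.6%, lower than the reckoning.

(The runs come from a simulation for substances that don't exist, noise included.)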